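Core numbered as a 1-benzoxepine: O1, C2 (=CHBr), C3–C4 (epoxide), C5, C5a (fusion CH), C6 (CMe2), C7 (CHBr), C8, C9, C9a (angular C(CH3)–O); ring A = cyclohexane, ring B = oxepane. The plan rests on the C9a–C5a bond of ring A: an oxygen-bearing quaternary carbon bonded directly to a CH that carries a two-carbon arm and is flanked by the C6 gem-dimethyl carbon.
That bond is cut to a ketone carbon (C9a) and an enoate β-carbon (C5a), two electrophiles joined by reductive ketyl–olefin coupling of the acyclic bromo keto enoate 10; ring A is formed first.
10 comes from pent-4-enal 1: aldol with silyl ketene acetal 2 sets the carbinol, inversion gives the C7 bromide, then ester → aldehyde → E-enoate with 8, and Wacker oxidation unveils the methyl ketone.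
Ring B is formed second: the ester arm of 11 becomes allyl, the tertiary alcohol is acylated with 14, and ring-closing metathesis gives the seven-membered unsaturated lactone 17.
Last, the C2 carbonyl becomes dibromomethylidene (18), the bromine syn to O1 is removed (19), and epoxidation of C3=C4 anti to the angular methyl closes the epoxide and gives 20.

Key step: step 7

Assumption: the oxazaborolidinone from N-tosyl-L-valine is taken to give the (3R)-aldol with an unbranched aldehyde; if the sense were opposite, the D-valine reagent would be used and nothing else changes.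

Step 1
Reactants: 1 pent-4-enal; 2 1-methoxy-2-methyl-1-(trimethylsiloxy)propene
Product: 3 methyl (3R)-3-hydroxy-2,2-dimethylhept-6-enoate
Conditions: N-tosyl-L-valine (1.1 equiv), BH3·THF (1.0 equiv), CH2Cl2, 0 → 20 °C; then 1 and 2 (1.2 equiv), −78 °C; pH 7 buffer, then 1 M HCl work-up
Reagents that add atoms: 2 (reactant above), COC(O[Si](C)(C)C)=C(C)C
Why: Kiyooka-type Mukaiyama aldol in which the aldehyde is activated on the boron of the oxazaborolidinone formed from N-tosyl-L-valine and BH3, the tosyl and isopropyl groups leave one aldehyde face open to the tetrasubstituted silyl ketene acetal, and this sets C3 as R while the terminal alkene, a masked methyl ketone, is inert.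

Step 2
Reactants: 3
Product: 5 methyl (3S)-3-bromo-2,2-dimethylhept-6-enoate, via triflate 4 (not isolated)
Conditions: Tf2O (1.3 equiv), 2,6-lutidine (2 equiv), CH2Cl2, −78 °C; then n-Bu4NBr (4 equiv), −78 → 20 °C
Reagents that add atoms: trifluoromethanesulfonic anhydride, O=S(=O)(OS(=O)(=O)C(F)(F)F)C(F)(F)F (its atoms stay only in 4); tetrabutylammonium bromide, CCCC[N+](CCCC)(CCCC)CCCC.[Br-]
Why: SN2 displacement of a secondary triflate by bromide with Walden inversion sets the C–Br centre as S; the carbon is neopentyl-like, which is why the best sulfonate leaving group is used, while the ester on the adjacent quaternary carbon disfavours ionisation and leaves no α-hydrogen for conjugated elimination, and the butenyl chain (unlike an oxygenated ketone surrogate) cannot act as a neighbouring group.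

Step 3
Reactants: 5
Product: 6 (3S)-3-bromo-2,2-dimethylhept-6-en-1-ol
Conditions: i-Bu2AlH (2.5 equiv), CH2Cl2, −78 → 0 °C; Rochelle salt work-up
Reagents that add atoms: none
Why: Reduction of the hindered ester with i-Bu2AlH to the primary alcohol is cleaner than stopping at the aldehyde, and the alkyl bromide, the terminal alkene and the stereocentre are not touched at these temperatures.

Step 4
Reactants: 6
Product: 7 (3S)-3-bromo-2,2-dimethylhept-6-enal
Conditions: Dess–Martin periodinane (1.3 equiv), NaHCO3, CH2Cl2, 0 → 20 °C
Reagents that add atoms: none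
Why: Dess–Martin oxidation of the neopentyl alcohol under buffered, non-basic conditions gives an aldehyde without α-hydrogen, which can neither epimerise nor lose HBr by enolisation.

Step 5
Reactants: 7; 8 trimethyl phosphonoacetate
Product: 9 methyl (2E,5S)-5-bromo-4,4-dimethylnona-2,8-dienoate
Conditions: 8 (1.2 equiv), NaH (1.1 equiv), THF, 0 °C; then 7, 0 → 20 °C
Reagents that add atoms: 8 (reactant above), COC(=O)CP(=O)(OC)OC
Why: Horner–Wadsworth–Emmons olefination of an α-quaternary aldehyde with a stabilised phosphonate anion gives the E-enoate, and the anion is too weak a base and too poor a nucleophile to attack the hindered secondary bromide.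

Step 6
Reactants: 9
Product: 10 methyl (2E,5S)-5-bromo-4,4-dimethyl-8-oxonon-2-enoate
Conditions: PdCl2 (10 mol%), CuCl (1 equiv), O2 (1 atm), DMF/H2O 7:1, 20 °C
Reagents that add atoms: water, O
Why: Tsuji–Wacker oxidation (Markovnikov hydroxypalladation of the terminal alkene, then β-hydride elimination) gives the methyl ketone with O2 and CuCl turning the palladium over, the electron-poor hindered enoate and the alkyl bromide stay as they are, and unveiling the ketone only now keeps the base-sensitive γ-bromo ketone out of all earlier basic steps.

Step 7
Reactants: 10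
Product: 11 methyl 2-[(1S,3S,6S)-3-bromo-6-hydroxy-2,2,6-trimethylcyclohexyl]acetate
Conditions: SmI2 (2.5 equiv, 0.1 M in THF), MeOH (4 equiv), THF, −78 → −20 °C, no HMPA; aqueous NH4Cl work-up
Reagents that add atoms: none
Why: Divalent samarium transfers one electron to the ketone of 10 to give a ketyl whose carbon adds to the enoate β-carbon in a 6-exo-trig closure of ring A, and a second electron and a proton from MeOH turn the α-ester radical into the saturated ester; the closest known reaction is the SmI2-mediated ketyl–olefin cyclisation of keto enoates run with an alcohol and without HMPA. Both new stereocentres (cyclohexyl C6 and C1 of 11, which become C9a and C5a) are set in a chair transition state in which the enoate arm is equatorial and the heavily solvated O–Sm group, almost linear at oxygen, avoids the syn-axial methyl of the CMe2 carbon and lies equatorial, which puts the methyl axial and the hydroxyl trans to the arm. Their sense relative to the existing C–Br centre follows from bromine lying equatorial in that chair, a preference that is not large next to CMe2, so the isomer with both new centres inverted is the expected minor product and is removed by chromatography here. The step needs chemoselectivity for C=O over C–Br: without HMPA at low temperature divalent samarium reduces a hindered secondary alkyl bromide far more slowly than it forms the ketyl that the activated alkene traps, and the CMe2 group holds the two ends together (Thorpe–Ingold effect) so that closure outruns simple reduction or pinacol coupling.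

Step 8
Reactants: 11
Product: 12 (3aS,5S,7aS)-5-bromo-4,4,7a-trimethyloctahydro-1-benzofuran-2-ol (lactol; both anomers)
Conditions: i-Bu2AlH (2.2 equiv), CH2Cl2, −78 °C; Rochelle salt work-up
Reagents that add atoms: none
Why: Partial reduction with i-Bu2AlH stops at the aldehyde oxidation level because the tertiary aluminium alkoxide formed first captures the tetrahedral intermediate as a five-membered cyclic aluminium acetal, and work-up gives the lactol.

Step 9
Reactants: 12
Product: 13 (1S,2S,4S)-4-bromo-1,3,3-trimethyl-2-(prop-2-en-1-yl)cyclohexan-1-ol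
Conditions: Ph3PCH3Br (4 equiv), KOtBu (3.8 equiv), THF, 0 → 20 °C
Reagents that add atoms: methyltriphenylphosphonium bromide, C[P+](c1ccccc1)(c1ccccc1)c1ccccc1.[Br-]
Why: Wittig methylenation of the lactol proceeds through its ring-opened hydroxy aldehyde form with excess ylide, and the equatorial bromide on a neopentyl-type carbon has no anti-periplanar hydrogen and survives the basic medium.

Step 10
Reactants: 13; 14 methacryloyl chloride
Product: 16 (1S,2S,4S)-4-bromo-1,3,3-trimethyl-2-(prop-2-en-1-yl)cyclohexyl 2-methylprop-2-enoate, via lithium alkoxide 15 (not isolated)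
Conditions: n-BuLi (1.05 equiv), THF, −78 °C; then 14 (1.3 equiv), −78 → 0 °C
Reagents that add atoms: 14 (reactant above), CC(=C)C(=O)Cl
Why: O-Acylation of the hindered tertiary alcohol through its lithium alkoxide with an acid chloride works because deprotonation is much faster than bromine–lithium exchange at −78 °C and the cold alkoxide is acylated long before it could displace the trans-1,4 bromide across the ring.

Step 11
Reactants: 16
Product: 17 (5aS,7S,9aS)-7-bromo-3,6,6,9a-tetramethyl-5,5a,6,7,8,9-hexahydro-1-benzoxepin-2(9aH)-one
Conditions: second-generation Grubbs catalyst (10 mol%), 1,4-benzoquinone (20 mol%), toluene (5 mM), 80 °C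
Reagents that add atoms: none
Why: Ring-closing metathesis of the methacrylate and allyl groups, held gauche as trans-diequatorial neighbours on the chair of ring A, closes ring B as the seven-membered lactone with loss of ethylene, the trisubstituted alkene is necessarily Z in the ring, and benzoquinone suppresses allyl-to-propenyl isomerisation.

Step 12
Reactants: 17
Product: 18 (5aS,7S,9aS)-7-bromo-2-(dibromomethylidene)-3,6,6,9a-tetramethyl-2,5,5a,6,7,8,9,9a-octahydro-1-benzoxepine
Conditions: CBr4 (4 equiv), PPh3 (8 equiv), toluene, 110 °C; chromatography on Et3N-washed silica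
Reagents that add atoms: carbon tetrabromide, BrC(Br)(Br)Br
Why: Wittig-type dibromomethylenation of the lactone carbonyl with Ph3P=CBr2 generated from PPh3 and CBr4 (the Ramirez reagent, as used for dihalomethylenation of lactones) proceeds by addition to C2, oxaphosphetane formation and loss of Ph3PO, and heat is needed because the carbonyl is conjugated and flanked by the tertiary C9a–O bond.

Step 13
Reactants: 18
Product: 19 (2E,5aS,7S,9aS)-7-bromo-2-(bromomethylidene)-3,6,6,9a-tetramethyl-2,5,5a,6,7,8,9,9a-octahydro-1-benzoxepine
Conditions: Pd(PPh3)4 (5 mol%), Bu3SnH (1.1 equiv), degassed toluene, 20 °C, dark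
Reagents that add atoms: none
Why: In this palladium-catalysed hydrostannolysis of a 1,1-dibromoalkene, zerovalent palladium inserts into the more exposed C–Br bond, here the one syn to O1 because the other is pressed against the C3 methyl group, and hydride transfer from tin with reductive elimination leaves the E monobromide, which like the alkyl bromide reacts far more slowly.

Step 14
Reactants: 19
Product: 20 CNP0375295.1, (2E,3R,4R,5aS,7S,9aS)-7-bromo-2-(bromomethylidene)-3,4-epoxy-3,6,6,9a-tetramethyldecahydro-1-benzoxepine
Conditions: dimethyldioxirane (1.2 equiv), acetone, −40 → 0 °C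
Reagents that add atoms: dimethyldioxirane, CC1(C)OO1
Why: Electrophilic epoxidation with neutral dimethyldioxirane should take the trisubstituted C3=C4 alkene, which is more nucleophilic than the enol ether double bond whose terminal carbon carries bromine, and approach from the face opposite the axial methyl groups on C9a and C6 sets C3 and C4 as R,R.

Compound list
1 | pent-4-enal | C=CCCC=O | starting material
2 | 1-methoxy-2-methyl-1-(trimethylsiloxy)propene | COC(O[Si](C)(C)C)=C(C)C | starting material
3 | methyl (3R)-3-hydroxy-2,2-dimethylhept-6-enoate | C=CCC[C@@H](O)C(C)(C)C(=O)OC | intermediate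
4 | methyl (3R)-2,2-dimethyl-3-(trifluoromethylsulfonyloxy)hept-6-enoate | C=CCC[C@@H](OS(=O)(=O)C(F)(F)F)C(C)(C)C(=O)OC | intermediate
5 | methyl (3S)-3-bromo-2,2-dimethylhept-6-enoate | C=CCC[C@H](Br)C(C)(C)C(=O)OC | intermediate
6 | (3S)-3-bromo-2,2-dimethylhept-6-en-1-ol | C=CCC[C@H](Br)C(C)(C)CO | intermediate
7 | (3S)-3-bromo-2,2-dimethylhept-6-enal | C=CCC[C@H](Br)C(C)(C)C=O | intermediate
8 | trimethyl phosphonoacetate | COC(=O)CP(=O)(OC)OC | starting material
9 | methyl (2E,5S)-5-bromo-4,4-dimethylnona-2,8-dienoate | C=CCC[C@H](Br)C(C)(C)/C=C/C(=O)OC | intermediate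
10 | methyl (2E,5S)-5-bromo-4,4-dimethyl-8-oxonon-2-enoate | CC(=O)CC[C@H](Br)C(C)(C)/C=C/C(=O)OC | intermediate
11 | methyl 2-[(1S,3S,6S)-3-bromo-6-hydroxy-2,2,6-trimethylcyclohexyl]acetate | CC1(C)[C@@H](Br)CC[C@](C)(O)[C@H]1CC(=O)OC | intermediate
12 | (3aS,5S,7aS)-5-bromo-4,4,7a-trimethyloctahydro-1-benzofuran-2-ol (both anomers) | CC1(C)[C@@H](Br)CC[C@]2(C)OC(O)C[C@@H]12 | intermediate
13 | (1S,2S,4S)-4-bromo-1,3,3-trimethyl-2-(prop-2-en-1-yl)cyclohexan-1-ol | CC1(C)[C@@H](Br)CC[C@](C)(O)[C@H]1CC=C | intermediate
14 | methacryloyl chloride | CC(=C)C(=O)Cl | starting material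
15 | lithium (1S,2S,4S)-4-bromo-1,3,3-trimethyl-2-(prop-2-en-1-yl)cyclohexan-1-olate | CC1(C)[C@@H](Br)CC[C@](C)([O-])[C@H]1CC=C.[Li+] | intermediate
16 | (1S,2S,4S)-4-bromo-1,3,3-trimethyl-2-(prop-2-en-1-yl)cyclohexyl 2-methylprop-2-enoate | CC1(C)[C@@H](Br)CC[C@](C)(OC(=O)C(C)=C)[C@H]1CC=C | intermediate
17 | (5aS,7S,9aS)-7-bromo-3,6,6,9a-tetramethyl-5,5a,6,7,8,9-hexahydro-1-benzoxepin-2(9aH)-one | CC1(C)[C@@H](Br)CC[C@]2(C)OC(=O)C(C)=CC[C@@H]12 | intermediate
18 | (5aS,7S,9aS)-7-bromo-2-(dibromomethylidene)-3,6,6,9a-tetramethyl-2,5,5a,6,7,8,9,9a-octahydro-1-benzoxepine | CC1(C)[C@@H](Br)CC[C@]2(C)OC(=C(Br)Br)C(C)=CC[C@@H]12 | intermediate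
19 | (2E,5aS,7S,9aS)-7-bromo-2-(bromomethylidene)-3,6,6,9a-tetramethyl-2,5,5a,6,7,8,9,9a-octahydro-1-benzoxepine | CC1(C)[C@@H](Br)CC[C@]2(C)O/C(=C/Br)C(C)=CC[C@@H]12 | intermediate
20 | CNP0375295.1, (2E,3R,4R,5aS,7S,9aS)-7-bromo-2-(bromomethylidene)-3,4-epoxy-3,6,6,9a-tetramethyldecahydro-1-benzoxepine | CC1(C)[C@@H](Br)CC[C@]2(C)O/C(=C/Br)[C@]3(C)O[C@@H]3C[C@@H]12 | target

Total step count: 14. Longest linear sequence: 14 steps, from 1 to 20.

Steps most likely to fail

Step 12. The ylide may add too slowly to the conjugated, hindered lactone carbonyl, or add to C4 in conjugate fashion, so that prolonged heating only degrades the lactone. The fallback sets out from 17 and replaces phosphorus-ylide olefination by titanium carbene methylenation followed by electrophilic bromination. Petasis methylenation with Cp2TiMe2 in toluene at 70 °C in the dark should give the exocyclic enol ether, the 2-methylidene diene F1. NBS with 2,6-lutidine in CH2Cl2 at −78 °C brominates the terminal enol ether carbon, and the bromo-oxocarbenium ion loses a proton to give the bromomethylidene compound, expected mainly as the Z isomer F2 with bromine on the open side next to O1; any 19 formed alongside is carried on with it. A second treatment with NBS and 2,6-lutidine brominates the same carbon again and comes back to the route at 18, whichever isomer went in.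

Step 2. Displacement at the neopentyl-type carbon may be slow enough for the triflate to ionise or eliminate, which would give alkenes, rearranged esters or a bromide of eroded enantiomeric purity. The fallback sets out from 3 and lets ring strain drive the substitution. LiOH in aqueous THF/MeOH at 40 °C gives the hydroxy acid F3. TsCl in pyridine at 0 °C activates the carboxyl group and closes the β-lactone F4 with retention at the carbinol carbon. MgBr2·OEt2 in Et2O opens the lactone by attack of bromide on the ring CH–O carbon with inversion to give the bromo acid F5. Trimethylsilyldiazomethane in toluene/MeOH then comes back to the route at 5.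

Step 14. Dimethyldioxirane may oxidise the bromo enol ether double bond as well as the ring alkene (loss of chemoselectivity), which would destroy the diene. The fallback sets out from 18, in which two bromine atoms deactivate the enol ether fully. Dimethyldioxirane in acetone should epoxidise only the C3=C4 alkene, from the same open face, to give the dibromo epoxide F6. The bromine syn to O1 is then removed with Pd(PPh3)4 and Bu3SnH (1.0 equiv, added slowly at 0 °C), which comes back to the route at 20.

Further compounds
F1 | step 12 | (5aS,7S,9aS)-7-bromo-3,6,6,9a-tetramethyl-2-methylidene-2,5,5a,6,7,8,9,9a-octahydro-1-benzoxepine | CC1(C)[C@@H](Br)CC[C@]2(C)OC(=C)C(C)=CC[C@@H]12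
F2 | step 12 | (2Z,5aS,7S,9aS)-7-bromo-2-(bromomethylidene)-3,6,6,9a-tetramethyl-2,5,5a,6,7,8,9,9a-octahydro-1-benzoxepine | CC1(C)[C@@H](Br)CC[C@]2(C)O/C(=C\Br)C(C)=CC[C@@H]12
F3 | step 2 | (3R)-3-hydroxy-2,2-dimethylhept-6-enoic acid | C=CCC[C@@H](O)C(C)(C)C(=O)O
F4 | step 2 | (4R)-4-(but-3-en-1-yl)-3,3-dimethyloxetan-2-one | C=CCC[C@H]1OC(=O)C1(C)C
F5 | step 2 | (3S)-3-bromo-2,2-dimethylhept-6-enoic acid | C=CCC[C@H](Br)C(C)(C)C(=O)O
F6 | step 14 | (3R,4R,5aS,7S,9aS)-7-bromo-2-(dibromomethylidene)-3,4-epoxy-3,6,6,9a-tetramethyldecahydro-1-benzoxepine | CC1(C)[C@@H](Br)CC[C@]2(C)OC(=C(Br)Br)[C@]3(C)O[C@@H]3C[C@@H]12
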